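**Retrosynthetic overview**
1. The gramine side chain is added last by a Mannich reaction at indole C3. The N-methyl group comes from LiAlH4 reduction of a (−)-menthyl carbamate, which also serves as N-protection and as the handle for selecting the enantiomer.
2. The piperidine and dihydrofuran rings, and both ring-fusion stereocentres, come from one acyl-Pictet–Spengler/rearrangement cascade with CH2O on a 2-(5-hydroxyindol-4-yl)tryptamine carbamate (forms C1–C9a and C4a–O).
3. The biaryl bond (indole C2 to indole C4′) comes from a Suzuki coupling of two halves of similar size: a tryptamine-derived indol-2-yl boronate and a 4-bromo-5-benzyloxy-7-methoxy-1-tosylindole.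
4. Boronate half: phenylhydrazine + 2,3-dihydrofuran (Fischer, first indole ring), OH to NH2, menthyl carbamate, Ir C–H borylation.
5. Bromide half: 1,3-difluorobenzene, nitration, ortho- then para-SNAr, bromination, Bartoli (second indole ring), N-tosylation. Ring order: the two indoles separately, then piperidine and dihydrofuran together.

Assumption: ring-fusion carbons are numbered as in β-carboline (C4a bears the ether O, C9a bears N9–H and the indol-4-yl carbon); the target is then (4aS,9aR). Primed locants refer to the methoxyindole unit.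

**Step 1**
Reactants: 1 phenylhydrazine; 2 2,3-dihydrofuran
Product: 5 tryptophol (2-(1H-indol-3-yl)ethanol), via 4-hydroxybutanal 3 (not isolated), via phenylhydrazone 4 (not isolated)
Conditions: 4% aq H2SO4/DMAc (1:1), 100 °C
Reagents that add atoms: none
Why: Fischer indole synthesis in which acid hydrates the enol ether to the aldehyde, whose phenylhydrazone undergoes [3,3]-sigmatropic rearrangement and loses NH3 to give the 3-(2-hydroxyethyl)indole.

**Step 2**
Reactants: 5 tryptophol
Product: 6 2-(1H-indol-3-yl)ethyl 4-methylbenzenesulfonate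
Conditions: TsCl (1.1 equiv), pyridine, CH2Cl2, 0 °C
Reagents that add atoms: p-toluenesulfonyl chloride, Cc1ccc(cc1)S(=O)(=O)Cl
Why: Selective O-sulfonylation of the primary alcohol (the indole N–H does not react without strong base) installs a leaving group.

**Step 3**
Reactants: 6 2-(1H-indol-3-yl)ethyl 4-methylbenzenesulfonate
Product: 7 3-(2-azidoethyl)-1H-indole
Conditions: NaN3 (1.5 equiv), DMF, 60 °C
Reagents that add atoms: sodium azide, [Na+].[N-]=[N+]=[N-]
Why: SN2 displacement of a primary tosylate by azide.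

**Step 4**
Reactants: 7 3-(2-azidoethyl)-1H-indole
Product: 8 tryptamine (2-(1H-indol-3-yl)ethanamine)
Conditions: H2 (1 atm), 10% Pd/C, MeOH, rt
Reagents that add atoms: none
Why: Catalytic hydrogenation reduces the azide to the primary amine with loss of N2 and leaves the indole untouched.

**Step 5**
Reactants: 8 tryptamine
Product: 9 (1R,2S,5R)-2-isopropyl-5-methylcyclohexyl N-[2-(1H-indol-3-yl)ethyl]carbamate
Conditions: (−)-menthyl chloroformate (1.05 equiv), Et3N, CH2Cl2, 0 °C → rt
Reagents that add atoms: (1R,2S,5R)-(−)-menthyl chloroformate, ClC(=O)O[C@@H]1C[C@H](C)CC[C@H]1C(C)C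
Why: N-acylation of the primary amine (carbamate formation) gives a group that later acts as N-acyliminium precursor, covalent resolving handle and latent N-methyl.

**Step 6**
Reactants: 9 menthyl tryptamine carbamate
Product: 10 (1R,2S,5R)-menthyl N-{2-[2-(4,4,5,5-tetramethyl-1,3,2-dioxaborolan-2-yl)-1H-indol-3-yl]ethyl}carbamate
Conditions: [Ir(cod)OMe]2 (2.5 mol %), dtbpy (5 mol %), B2pin2 (1.0 equiv), THF, 60 °C
Reagents that add atoms: bis(pinacolato)diboron, CC1(C)OB(OC1(C)C)B1OC(C)(C)C(C)(C)O1
Why: Iridium-catalysed C–H borylation (Hartwig–Miyaura type) of a 3-substituted N–H indole takes place at C2.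

**Step 7**
Reactants: 11 1,3-difluorobenzene
Product: 12 2,4-difluoro-1-nitrobenzene
Conditions: HNO3 (1.1 equiv), conc. H2SO4, 0–10 °C
Reagents that add atoms: nitric acid, O[N+](=O)[O-]
Why: Electrophilic aromatic nitration at C4, the unhindered position ortho to one fluorine and para to the other.

**Step 8**
Reactants: 12 2,4-difluoro-1-nitrobenzene
Product: 13 4-fluoro-2-methoxy-1-nitrobenzene
Conditions: MeOH (1.05 equiv), KOtBu (1.05 equiv), toluene, 0 °C
Reagents that add atoms: methanol, CO
Why: SNAr in a non-polar solvent, where the potassium alkoxide is delivered by coordination to the nitro group and replaces only the ortho fluorine.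

**Step 9**
Reactants: 13 4-fluoro-2-methoxy-1-nitrobenzene
Product: 14 4-(benzyloxy)-2-methoxy-1-nitrobenzene
Conditions: BnOH (1.1 equiv), KOtBu (1.15 equiv), THF, 0 °C → rt
Reagents that add atoms: benzyl alcohol, OCc1ccccc1
Why: SNAr of the remaining fluorine para to the nitro group by benzyloxide installs the protected phenol oxygen.

**Step 10**
Reactants: 14 4-(benzyloxy)-2-methoxy-1-nitrobenzene
Product: 15 1-(benzyloxy)-2-bromo-5-methoxy-4-nitrobenzene
Conditions: NBS (1.05 equiv), DMF, 50 °C, dark
Reagents that add atoms: N-bromosuccinimide, O=C1CCC(=O)N1Br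
Why: Electrophilic aromatic bromination goes para to OMe and ortho to OBn (meta to NO2), because the site between the two oxygens is hindered and the site ortho to NO2 is deactivated.

**Step 11**
Reactants: 15 1-(benzyloxy)-2-bromo-5-methoxy-4-nitrobenzene
Product: 17 5-(benzyloxy)-4-bromo-7-methoxy-1H-indole, via nitrosoarene 16 (not isolated)
Conditions: CH2=CHMgBr (3.3 equiv), THF, −45 °C; sat. aq NH4Cl
Reagents that add atoms: vinylmagnesium bromide, C=C[Mg]Br
Why: Bartoli indole synthesis, in which the Grignard reagent reduces NO2 to the nitrosoarene, a second equivalent adds at oxygen, and a [3,3]-shift to the only free ortho carbon (promoted by the ortho-OMe) followed by cyclisation gives the 7-methoxyindole while the aryl bromide survives at −45 °C.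

**Step 12**
Reactants: 17 5-(benzyloxy)-4-bromo-7-methoxy-1H-indole
Product: 18 5-(benzyloxy)-4-bromo-7-methoxy-1-tosyl-1H-indole
Conditions: TsCl (1.2 equiv), Bu4NHSO4 (cat.), 50% aq NaOH, CH2Cl2, 0 °C → rt
Reagents that add atoms: p-toluenesulfonyl chloride, Cc1ccc(cc1)S(=O)(=O)Cl
Why: Phase-transfer N-sulfonylation, which deactivates C3 of this electron-rich indole towards formaldehyde and acid in step 15.

**Step 13**
Reactants: 10 indol-2-yl boronate; 18 5-(benzyloxy)-4-bromo-7-methoxy-1-tosyl-1H-indole
Product: 19 (1R,2S,5R)-menthyl N-{2-[2-(5-(benzyloxy)-7-methoxy-1-tosyl-1H-indol-4-yl)-1H-indol-3-yl]ethyl}carbamate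
Conditions: XPhos Pd G3 (5 mol %), 0.5 M aq K3PO4 (3 equiv), THF, 40 °C
Reagents that add atoms: none
Why: Suzuki–Miyaura coupling with a dialkylbiarylphosphine palladacycle, which couples ortho-substituted bromides fast enough to outrun protodeboronation of the 2-indolyl boronate.

**Step 14**
Reactants: 19 benzyl-protected biaryl carbamate
Product: 20 (1R,2S,5R)-menthyl N-{2-[2-(5-hydroxy-7-methoxy-1-tosyl-1H-indol-4-yl)-1H-indol-3-yl]ethyl}carbamate
Conditions: H2 (1 atm), 10% Pd/C, EtOAc/MeOH, rt
Reagents that add atoms: none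
Why: Hydrogenolysis of the benzyl ether frees the phenol while carbamate, sulfonamide and both indoles are inert.

**Step 15**
Reactants: 20 phenol biaryl carbamate
Product: 23 (4aS,9aR)-pentacyclic menthyl carbamate (2-menthyloxycarbonyl-1,3,4,9-tetrahydro-β-carboline with C9a bonded to C4′ and C4a bonded through O to C5′ of 7′-methoxy-1′-tosylindole; N9–H), via N-acyliminium ion 21 (not isolated), via azaspiroindolenine 22 (not isolated)
Conditions: (CH2O)n (1.5 equiv), TFA/ClCH2CH2Cl (1:5), rt → 60 °C; then SiO2 chromatography and crystallisation to separate the two cis epimers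
Reagents that add atoms: formaldehyde (used as paraformaldehyde), C=O
Why: Acyl-Pictet–Spengler/Mannich cascade in which the N-acyliminium ion first spirocyclises at C3 (interrupted Pictet–Spengler), the spiroindolenine re-opens by retro-Mannich and closes at the aryl-bearing C2, and the resulting tertiary benzylic C3 cation is captured by the ortho phenol, which can only reach the face syn to its own aryl group so the ring fusion is cis; the remote menthyl group gives no useful face selectivity, so both cis epimers form (about 1:1) and, being diastereomers, are separated, with the (4aS,9aR) isomer (assigned by X-ray against the known menthyl centres) carried on.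

**Step 16**
Reactants: 23 (4aS,9aR)-pentacyclic menthyl carbamate
Product: 24 (4aS,9aR)-2-methyl pentacyclic amine (as 23 but N2–CH3 and N1′–H; indole C3′–H)
Conditions: LiAlH4 (8 equiv), THF, reflux; Fieser work-up
Reagents that add atoms: none
Why: Hydride reduction of the carbamate carbonyl to N–CH3 releases menthol, hydride attack at sulfur cleaves the N-sulfonylindole, and the two quaternary stereocentres cannot epimerise.

**Step 17**
Reactants: 24 (4aS,9aR)-2-methyl pentacyclic amine
Product: 25 target, (4aS,9aR)-3′-[(dimethylamino)methyl] derivative of 24 (CNP0318114.2)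
Conditions: 40% aq Me2NH (1.2 equiv), 37% aq CH2O (1.1 equiv), AcOH, 0 °C → rt
Reagents that add atoms: formaldehyde, C=O; dimethylamine, CNC
Why: Mannich reaction (gramine synthesis) in which the iminium ion attacks C3′ of the electron-rich indole, the most nucleophilic carbon, while the hindered indoline N–H gives at most a reversible aminal and the stereocentres are untouched.

**Compound list**
1 | phenylhydrazine | NNc1ccccc1 | starting material
2 | 2,3-dihydrofuran | C1=COCC1 | starting material
3 | 4-hydroxybutanal (in equilibrium with 2-hydroxytetrahydrofuran) | OCCCC=O | intermediate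
4 | 4-hydroxybutanal (E)-phenylhydrazone | OCCC/C=N/Nc1ccccc1 | intermediate
5 | tryptophol, 2-(1H-indol-3-yl)ethanol | OCCc1c[nH]c2ccccc12 | intermediate
6 | 2-(1H-indol-3-yl)ethyl 4-methylbenzenesulfonate | Cc1ccc(cc1)S(=O)(=O)OCCc1c[nH]c2ccccc12 | intermediate
7 | 3-(2-azidoethyl)-1H-indole | [N-]=[N+]=NCCc1c[nH]c2ccccc12 | intermediate
8 | tryptamine | NCCc1c[nH]c2ccccc12 | intermediate
9 | (1R,2S,5R)-menthyl N-[2-(1H-indol-3-yl)ethyl]carbamate | O=C(NCCc1c[nH]c2ccccc12)O[C@@H]1C[C@H](C)CC[C@H]1C(C)C | intermediate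
10 | (1R,2S,5R)-menthyl N-{2-[2-(pinacolatoboryl)-1H-indol-3-yl]ethyl}carbamate | O=C(NCCc1c(B3OC(C)(C)C(C)(C)O3)[nH]c2ccccc12)O[C@@H]1C[C@H](C)CC[C@H]1C(C)C | intermediate
11 | 1,3-difluorobenzene | Fc1cccc(F)c1 | starting material
12 | 2,4-difluoro-1-nitrobenzene | [O-][N+](=O)c1ccc(F)cc1F | intermediate
13 | 4-fluoro-2-methoxy-1-nitrobenzene | COc1cc(F)ccc1[N+](=O)[O-] | intermediate
14 | 4-(benzyloxy)-2-methoxy-1-nitrobenzene | COc1cc(OCc2ccccc2)ccc1[N+](=O)[O-] | intermediate
15 | 1-(benzyloxy)-2-bromo-5-methoxy-4-nitrobenzene | COc1cc(OCc2ccccc2)c(Br)cc1[N+](=O)[O-] | intermediate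
16 | 1-(benzyloxy)-2-bromo-5-methoxy-4-nitrosobenzene | COc1cc(OCc2ccccc2)c(Br)cc1N=O | intermediate
17 | 5-(benzyloxy)-4-bromo-7-methoxy-1H-indole | COc1cc(OCc3ccccc3)c(Br)c2cc[nH]c12 | intermediate
18 | 5-(benzyloxy)-4-bromo-7-methoxy-1-tosyl-1H-indole | COc1cc(OCc3ccccc3)c(Br)c2ccn(S(=O)(=O)c4ccc(C)cc4)c12 | intermediate
19 | (1R,2S,5R)-menthyl N-{2-[2-(5-(benzyloxy)-7-methoxy-1-tosyl-1H-indol-4-yl)-1H-indol-3-yl]ethyl}carbamate | O=C(NCCc1c(-c3c(OCc5ccccc5)cc(OC)c4n(S(=O)(=O)c6ccc(C)cc6)ccc34)[nH]c2ccccc12)O[C@@H]1C[C@H](C)CC[C@H]1C(C)C | intermediate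
20 | (1R,2S,5R)-menthyl N-{2-[2-(5-hydroxy-7-methoxy-1-tosyl-1H-indol-4-yl)-1H-indol-3-yl]ethyl}carbamate | O=C(NCCc1c(-c3c(O)cc(OC)c4n(S(=O)(=O)c5ccc(C)cc5)ccc34)[nH]c2ccccc12)O[C@@H]1C[C@H](C)CC[C@H]1C(C)C | intermediate
21 | N-methylidene N-acyliminium ion of 20 (trifluoroacetate) | C=[N+](CCc1c(-c3c(O)cc(OC)c4n(S(=O)(=O)c5ccc(C)cc5)ccc34)[nH]c2ccccc12)C(=O)O[C@@H]1C[C@H](C)CC[C@H]1C(C)C.[O-]C(=O)C(F)(F)F | intermediate
22 | azaspiroindolenine: 1′-(menthyloxycarbonyl)-2-(5-hydroxy-7-methoxy-1-tosylindol-4-yl)spiro[indole-3,3′-pyrrolidine], both spiro epimers (centre erased on ring-opening) | O=C(O[C@@H]1C[C@H](C)CC[C@H]1C(C)C)N1CCC2(C1)C(-c3c(O)cc(OC)c4n(S(=O)(=O)c5ccc(C)cc5)ccc34)=Nc1ccccc12 | intermediate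
23 | (4aS,9aR)-pentacyclic menthyl carbamate (cis-fused benzofuro[3,2-b]indoline; N2–CO2-menthyl, N1′–Ts, N9–H) | COc1cc2c(c3ccn(S(=O)(=O)c4ccc(C)cc4)c13)[C@@]13CN(C(=O)O[C@@H]4C[C@H](C)CC[C@H]4C(C)C)CC[C@]1(O2)c1ccccc1N3 | intermediate
24 | (4aS,9aR)-2-methyl pentacyclic amine (N1′–H, C3′–H) | COc1cc2c(c3cc[nH]c13)[C@@]13CN(C)CC[C@]1(O2)c1ccccc1N3 | intermediate
25 | target CNP0318114.2, (4aS,9aR) | COc1cc2c(c3c(CN(C)C)c[nH]c13)[C@@]13CN(C)CC[C@]1(O2)c1ccccc1N3 | target

**Totals**
Total step count: 17. Longest linear sequence: 11 steps (steps 1–6 or 7–12, then 13–17).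

**Three steps most likely to fail**

Step 11 (Bartoli on a crowded, electron-rich nitroarene; yields are typically modest). The fallback sets out from 15 and comes back at 17. The nitro group is reduced with Fe/NH4Cl (EtOH/H2O, 70 °C; aryl bromide and benzyl ether survive) to 4-(benzyloxy)-5-bromo-2-methoxyaniline F1. NIS (MeCN, 0 °C) iodinates the only free position ortho to NH2, giving 4-(benzyloxy)-3-bromo-2-iodo-6-methoxyaniline F2. Sonogashira coupling with ethynyltrimethylsilane at the C–I bond (PdCl2(PPh3)2, CuI, Et3N, rt) gives 4-(benzyloxy)-3-bromo-6-methoxy-2-[(trimethylsilyl)ethynyl]aniline F3. TBAF in THF at reflux removes the silyl group and closes the pyrrole ring by 5-endo-dig hydroamination to 17.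

Step 13 (Suzuki coupling of a protodeboronation-prone 2-indolyl boronate with a di-ortho-substituted bromide). The fallback sets out from 18 and comes back at 19, building the first indole ring during the union instead of before it. Commercial but-3-yn-1-amine is acylated with (−)-menthyl chloroformate (Et3N, CH2Cl2) to (1R,2S,5R)-menthyl N-(but-3-yn-1-yl)carbamate F4. Copper-free Sonogashira coupling with 18 (PdCl2(MeCN)2, XPhos, Cs2CO3, MeCN, 80 °C) gives (1R,2S,5R)-menthyl N-{4-[5-(benzyloxy)-7-methoxy-1-tosyl-1H-indol-4-yl]but-3-yn-1-yl}carbamate F5. Larock heteroannulation with commercial 2-iodoaniline (Pd(OAc)2, LiCl, K2CO3, DMF, 100 °C) places the bulky aryl group at C2 and the aminoethyl chain at C3 and gives 19.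

Step 15 (the cascade may stop at the spiroindolenine, and the two menthyl epimers may not separate). The fallback sets out from 20 and comes back at 24, replacing separation of covalent diastereomers by a classical salt resolution. The cascade is run as in step 15 and the unseparated mixture of 23 and the (4aR,9aS) ring-fusion epimer of 23 F6 is reduced with LiAlH4 as in step 16. This gives racemic amine, that is 24 together with the (4aR,9aS) enantiomer of 24 F7. The racemate is resolved by crystallising the O,O′-di-p-toluoyltartrate salt of 24 F8 from EtOH/acetone (the acid is used as the enantiomer with which 24 gives the less soluble salt), and aq NaHCO3 liberates 24.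

**Further compounds**
F1 | step 11 | 4-(benzyloxy)-5-bromo-2-methoxyaniline | COc1cc(OCc2ccccc2)c(Br)cc1N
F2 | step 11 | 4-(benzyloxy)-3-bromo-2-iodo-6-methoxyaniline | COc1cc(OCc2ccccc2)c(Br)c(I)c1N
F3 | step 11 | 4-(benzyloxy)-3-bromo-6-methoxy-2-[(trimethylsilyl)ethynyl]aniline | COc1cc(OCc2ccccc2)c(Br)c(C#C[Si](C)(C)C)c1N
F4 | step 13 | (1R,2S,5R)-menthyl N-(but-3-yn-1-yl)carbamate | C#CCCNC(=O)O[C@@H]1C[C@H](C)CC[C@H]1C(C)C
F5 | step 13 | (1R,2S,5R)-menthyl N-{4-[5-(benzyloxy)-7-methoxy-1-tosyl-1H-indol-4-yl]but-3-yn-1-yl}carbamate | O=C(NCCC#Cc1c(OCc3ccccc3)cc(OC)c2n(S(=O)(=O)c4ccc(C)cc4)ccc12)O[C@@H]1C[C@H](C)CC[C@H]1C(C)C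
F6 | step 15 | (4aR,9aS) ring-fusion epimer of 23 | COc1cc2c(c3ccn(S(=O)(=O)c4ccc(C)cc4)c13)[C@]13CN(C(=O)O[C@@H]4C[C@H](C)CC[C@H]4C(C)C)CC[C@@]1(O2)c1ccccc1N3
F7 | step 15 | (4aR,9aS) enantiomer of 24 | COc1cc2c(c3cc[nH]c13)[C@]13CN(C)CC[C@@]1(O2)c1ccccc1N3
F8 | step 15 | O,O′-di-p-toluoyltartrate salt of 24 (one enantiomer of the acid, whose configuration the SMILES omits) | COc1cc2c(c3cc[nH]c13)[C@@]13C[NH+](C)CC[C@]1(O2)c1ccccc1N3.[O-]C(=O)C(OC(=O)c1ccc(C)cc1)C(OC(=O)c1ccc(C)cc1)C(=O)O
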